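Compound numbers 1–29 are those of the steps and the compound list. Locants C1–C15 are the target's throughout, and "upper face" means the face of the six-membered ring that carries C1 and C11.

## The problem

Target 29 is a monocyclic elemane: a cyclohexane (C5–C10) with five stereocentres, four of them contiguous (C5–C8) and one quaternary (C10), and no second ring to relay stereochemistry. C10 carries C14H3 and the vinyl group C1=C2, C5 carries C4(=C3H2)–C15H2OH, C6 a free hydroxyl, C7 the acrylic acid C11(=C13H2)–C12O2H, and C8 the (Z)-4-acetoxy-2-methylbut-2-enoate. C1 and C11 lie on the upper face; C14, C4, O6 and O8 lie on the lower face. In the chair, O6, C11 and O8 are equatorial, while C4 and the vinyl group are axial. C7 therefore sits in its thermodynamically preferred position and tolerates enolisable intermediates, whereas C5, C6, C8 and C10 must be set kinetically and in the right absolute sense. The Z-enoate with its allylic acetate isomerises under acyl activation, is ionised by zerovalent palladium, and survives neither saponification, hydride nor strong base. The 6-hydroxy/12-acid pair closes to the 6,12-lactone under acid, and three terminal alkenes exclude hydrogenolysis, so the endgame must be near neutral. The enabling feature is that C1 and C11 are cis and 1,4-related, so they can be joined as a two-carbon bridge that turns the ring into a bicyclo[2.2.2]octene. The cis pair C4/O6 is the imprint of a cis enol ether, and O6 and C15 close to a five-membered acetal whose carbon can carry a face-controlling chiral alkoxy group.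

## Retrosynthesis

The last disconnection re-closes O6 onto C15: diol 29 is the hydride-reduction product of α-methylene lactol 28. Keeping O6 in a hemiacetal until the final step is preferred to a protected 6,15-diol, because no earlier intermediate can then lactonise onto C12 and no final deprotection is needed. Cutting C4=C3 leads to lactol 27, which asks for an aldehyde α-methylenation next to esters and a free acid. The lactone-enolate alternative would need strong base and then a selective lactone reduction among three ester groups.

In 26 the lactol and the acid of 27 are masked as a menthyl acetal and a 4-methoxybenzyl ester, both removable in one aqueous acid treatment. The C8–O acyl bond is then cut to alcohol 19 and acid 24. The acid is brought in with its acetate already in place, since no selective acetylation is possible later. Its Z geometry is taken from the ring of butenolide 20 (through 23) instead of from an olefination. The forward step must acylate an equatorial secondary alcohol without Z-to-E isomerisation.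

Cutting C11–C12 (carbonylation of enol triflate 17, giving 18 and, after desilylation, 19) and then C1=C2 (Wittig reaction of aldehyde 16) leads back through 15 and 14 to keto ester 13, which lacks C12 and C2. The triflate is made before the ester is reduced, so that the hydride meets a single carbonyl group. The carbonylation precedes attachment of the side chain, so that the allylic acetate never meets zerovalent palladium.

Reconnecting C1 to C11 converts monocyclic 13 into the bicyclic α-hydroxy ketal 12; the forward reaction is an oxidative fragmentation of the C11–C1 bond. It is chosen over ketal hydrolysis and glycol cleavage because the acid needed for the hindered ketal would also remove the acetal that protects O6 and C15. Removing the silyl group and O8 (hydroboration of 9 to 11) and then C13 (methyl addition to ketone 8) simplifies 12 to the cycloadduct. The rigid bicycle is what allows O8 to be placed by steric approach control.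

The key disconnection cuts C5–C10 and C6–C7 of 8, giving dienone 7 and the enantiopure dihydrofuran 5. One cycloaddition closes the carbocycle and sets C5, C6, C7 and C10, and it delivers C4, C15 and O6 in the dienophile. Competing cuts of the ring each set fewer centres (see below). The forward reaction must be regioselective, endo-selective and face-selective.

Dienone 7 comes from phenol 6 by oxidative dearomatisation. Dihydrofuran 5 comes from lactol 3, lactone 2 and the menthyloxy butenolide 1, a crystalline single diastereomer. The controlling acetal centre is therefore purchased, and no acetal epimers have to be separated.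

## Roads not taken

Alternative 1: The cut is C7–C8. An acyclic aldehyde A2 (C8 aldehyde, trisubstituted C7=C11 alkene) would close under a dialkylaluminium chloride Lewis acid in a carbonyl-ene reaction to cyclohexanol A1, with the new isopropenyl group trans to the C8 hydroxyl.
- Merit: O8 arrives with the target configuration from a chair transition state, without hydroboration or protecting-group traffic at C8. In this respect it is better than the chosen plan, which relies on a steric argument in step 6.
- Weak points: the hard stereochemistry (quaternary C10 beside C5 and C6) must already be present in A2, so the key step sets only C7 and C8. The transition state must carry the C5 ester and the C10 vinyl group axial. After the key step C12 is still a methyl group, which needs a two-level allylic oxidation beside other alkenes. C4 is only a carboxyl carbon, so C3 and C15 need two further C–C bonds at a hindered position.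
- Comparison: the chosen plan sets four centres in its key step, brings C4 and C15 in with the dienophile, and reaches C12 by carbonylation.

Alternative 2: The cut is C6–O and C5–Br, with no C–C bond formed. The achiral diene acid A4, one Birch reduction–methylation from an aromatic acid, would be desymmetrised by catalyst-controlled bromolactonisation to A3.
- Merit: this is the shortest access to an enantioenriched C10, and it is catalytic in chirality, where the chosen plan uses a stoichiometric auxiliary. C1 is already a carboxyl carbon on C10.
- Weak points: only C10 is durably set. C6 in A3 is at the ketone oxidation level and must be set again. C5 carries a neopentyl secondary bromide at which C4 must be attached without evident control. C7 needs a carbon substituent between two carbonyl-level carbons. The electron-rich enol ethers are prone to fast uncatalysed bromination.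
- Comparison: it reaches a chiral intermediate sooner, but C5, C6, C7 and C8 would each need their own controlled step, so the route to the five-centre array is far longer.

Alternative 3: The cut is C5–C10 and C8–C9. Bromopyrone A6 and methacrolein A7 would combine under a chiral oxazaborolidinium Lewis acid to the bridged lactone A5.
- Merit: the logic matches the chosen plan (cycloaddition, then bridge opening), and it is catalytic. It is better on two counts: O8 is delivered with the right configuration by the lactone bridge, and C1 is already an aldehyde, one step from the vinyl group, where the chosen plan needs three.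
- Weak points: C6 and C7 remain sp2 (C6=C7–Br), so O6 and C11 must later be added trans across a trisubstituted alkene with face control. C4 lacks C3 and C15. α-Substituted enals give uncertain endo/exo ratios with pyrones, and the adducts lose CO2 on heating.
- Comparison: it sets three centres (C5, C8, C10) and leaves the contiguous C6/C7 pair. The chosen plan sets C5, C6, C7 and C10 and leaves only C8, which is addressed by hydroboration of a rigid bicycle.

Key step: step 4

Assumption: 1, 6 and 20 are taken as purchasable; after step 4 the configuration at C15 no longer matters, so later anomerisation there is harmless.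

## Steps

Step 1
Reactants: 1 (5R)-5-[(1R,2S,5R)-menthyloxy]furan-2(5H)-one
Product: 2 (5R)-5-[(1R,2S,5R)-menthyloxy]dihydrofuran-2(3H)-one
Conditions: H2 (1 atm), Pd/C, EtOAc, rt
Reagents that add atoms: none
Why: Heterogeneous hydrogenation of the conjugated C=C; the acetal stereocentre, the source of all absolute configuration in the route, is untouched.

Step 2
Reactants: 2 (5R)-5-[(1R,2S,5R)-menthyloxy]dihydrofuran-2(3H)-one
Product: 3 (5R)-5-[(1R,2S,5R)-menthyloxy]tetrahydrofuran-2-ol (both anomers)
Conditions: i-Bu2AlH, CH2Cl2, −78 °C; aq. potassium sodium tartrate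
Reagents that add atoms: none
Why: Partial reduction of a γ-lactone; the tetrahedral aluminate is stable at −78 °C and gives the lactol on work-up, and the alkoxy acetal carbon is inert.

Step 3
Reactants: 3 (5R)-5-[(1R,2S,5R)-menthyloxy]tetrahydrofuran-2-ol
Product: 5 (2S)-2-[(1R,2S,5R)-menthyloxy]-2,3-dihydrofuran, via anomeric mesylate 4 (not isolated)
Conditions: MsCl, Et3N, CH2Cl2, −40 °C → reflux
Reagents that add atoms: methanesulfonyl chloride, CS(=O)(=O)Cl (its atoms are carried only in 4)
Why: Dehydration of a lactol through its anomeric sulfonate (ionisation assisted by the ring oxygen, then deprotonation at C3) is the standard entry to 2,3-dihydrofurans. The medium stays basic, so the acetal centre cannot epimerise and loss of menthol to furan is avoided; 5 is purified on base-washed silica.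

Step 4
Reactants: 6 2-methoxy-3-methylphenol; 5 (2S)-2-[(1R,2S,5R)-menthyloxy]-2,3-dihydrofuran
Product: 8 endo cycloadduct (bicyclo[2.2.2]octenone cis-fused to the 2-menthyloxyoxolane), via dienone 7 (not isolated)
Conditions: PhI(OAc)2, NaHCO3, MeOH, 0 °C → 40 °C (6 added slowly to 5 and the oxidant)
Reagents that add atoms: methanol, CO
Why: PhI(OAc)2 oxidises 6 in methanol (ligand exchange at iodine, methanol attack at the methoxy-bearing ortho carbon) to dienone 7, which is trapped by enol ether 5 in an inverse-electron-demand Diels–Alder reaction, the established behaviour of 6,6-dimethoxycyclohexa-2,4-dienones towards 2,3-dihydrofuran and other enol ethers. The cyclohexane C5–C10 is closed by the concerted suprafacial [4+2] union of the diene C10=C9–C8=C7 with the alkene C5=C6 (bonds C5–C10 and C6–C7), inside a bicyclo[2.2.2]octenone whose keto-ketal bridge is C11–C1. Regiochemistry follows the dienone polarisation: the nucleophilic β-carbon of the enol ether (C5) bonds to the δ-terminus C10, which has the largest LUMO coefficient, and the oxygen-bearing C6 bonds to C7 next to the ketone. C10 and C7 are fixed relative to each other by the bridge; C5 and C6 are cis because the dienophile is a ring alkene, and the endo rule places C4 and O6 under the diene, syn to C8=C9 and trans to the C1–C11 bridge, which is the target's relative configuration at all four new centres. Absolute configuration comes from C15: the pseudo-axial menthyloxy group covers one face of the dihydrofuran and would be pushed into the diene in the endo transition state, so the dienone adds anti to it. The step therefore needs regio, endo and facial selectivity; the first two are general for this dienone class, the third rests on the acetal substituent, and because the auxiliary stays attached any wrong-face adduct is a separable diastereomer, not the enantiomer. NaHCO3 neutralises the acetic acid released so that 5 neither adds methanol nor loses menthol, and the methyl group of 7 slows its self-dimerisation, in which the methyl-bearing double bond is the 2π partner.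

Step 5
Reactants: 8 endo cycloadduct
Product: 9 C11 tertiary alcohol (new methyl C13 syn to the C8=C9 bond)
Conditions: MeLi, THF, −78 °C
Reagents that add atoms: methyllithium, [Li]C
Why: 1,2-Addition to a non-enolisable ketone (its only α-hydrogen is at bridgehead C7); attack should come from the alkene side, the open face of bicyclo[2.2.2]oct-5-en-2-ones. The C11 configuration is erased in step 8 and matters only for the face selectivity of step 6.

Step 6
Reactants: 9 C11 tertiary alcohol
Product: 11 C8,C11-diol (C8 hydroxyl syn to the oxolane), via C8 alkylborane 10 (not isolated)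
Conditions: BH3·THF, THF, 0 °C → rt; then NaOH, H2O2, 0 °C
Reagents that add atoms: borane–tetrahydrofuran, B.C1CCOC1 (boron is carried only in 10); hydrogen peroxide, OO
Why: Hydroboration–oxidation; boron should go to C8, away from the quaternary bridgehead C10, and from the alkene face syn to the oxolane, because the other face is screened over C8 by the C13 methyl and over C9 by a ketal methoxy group. Syn addition and retentive C–B oxidation then place O8 cis to O6 and trans to C11, as in 29.

Step 7
Reactants: 11 C8,C11-diol
Product: 12 C8 tert-butyldimethylsilyl ether (C11 hydroxyl free)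
Conditions: TBSCl, imidazole, DMF, rt
Reagents that add atoms: tert-butyldimethylsilyl chloride, CC(C)(C)[Si](C)(C)Cl
Why: Silylation with the chloride and imidazole distinguishes the secondary C8 hydroxyl from the tertiary C11 hydroxyl, which must stay free for step 8.

Step 8
Reactants: 12 C8 silyl ether
Product: 13 keto ester (C10 methyl ester C1 and C7 acetyl C11/C13 on the upper face; C8 silyl ether and the fused 2-menthyloxyoxolane on the lower face)
Conditions: PhI(OAc)2, I2, CH2Cl2, visible light, rt
Reagents that add atoms: none
Why: Hypoiodite (alkoxy-radical) β-fragmentation: the C11 alkoxy radical should cleave the C11–C1 bond, since this gives a tertiary radical stabilised by two methoxy oxygens and releases the bicyclic strain; oxidation of that radical to the dialkoxycarbenium ion and loss of one methyl group to acetate leaves the C10 methyl ester, and C11 becomes the methyl ketone. The non-aqueous, weakly acidic medium spares the acetal that aqueous ketal hydrolysis would destroy, and C7 remains the equatorial, thermodynamically preferred epimer.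

Step 9
Reactants: 13 keto ester
Product: 14 enol triflate (C7 bears C(OTf)=CH2)
Conditions: KN(SiMe3)2, THF, −78 °C; then PhNTf2, −78 → 0 °C
Reagents that add atoms: N-phenylbis(trifluoromethanesulfonimide), O=S(=O)(N(c1ccccc1)S(=O)(=O)C(F)(F)F)C(F)(F)F
Why: Kinetic deprotonation of the methyl ketone at C13 with a hindered amide base and O-sulfonylation give the terminal enol triflate. The C10 ester has no α-hydrogen and the hindered C7–H is not removed, so neither epimerisation nor β-elimination of O6 or O8 is expected.

Step 10
Reactants: 14 enol triflate
Product: 15 primary alcohol (C1 as CH2OH)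
Conditions: i-Bu2AlH, CH2Cl2, −78 → 0 °C
Reagents that add atoms: none
Why: Reduction of the only ester to the primary alcohol; enol triflate, silyl ether and acetal are stable to this hydride at low temperature.

Step 11
Reactants: 15 primary alcohol
Product: 16 aldehyde (C1 as CHO)
Conditions: Dess–Martin periodinane, pyridine, CH2Cl2, 0 °C → rt
Reagents that add atoms: none
Why: Dess–Martin oxidation under buffered conditions; the aldehyde sits on quaternary C10 and cannot enolise.

Step 12
Reactants: 16 aldehyde
Product: 17 vinyl compound (C10 bears C1=C2)
Conditions: Ph3PCH3Br, KOt-Bu, THF, 0 °C; then 16, 0 °C → rt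
Reagents that add atoms: methyltriphenylphosphonium bromide, C[P+](c1ccccc1)(c1ccccc1)c1ccccc1.[Br-]
Why: Wittig methylenation of the non-enolisable neopentyl aldehyde installs C2; the ylide should not attack the enol triflate at this temperature.

Step 13
Reactants: 17 vinyl compound
Product: 18 4-methoxybenzyl acrylate (C7 bears C(=CH2)CO2CH2C6H4OMe)
Conditions: Pd(OAc)2 (10 mol %), PPh3, CO (1 atm), 4-MeOC6H4CH2OH, Et3N, DMF, 60 °C
Reagents that add atoms: carbon monoxide, [C-]#[O+]; 4-methoxybenzyl alcohol, COc1ccc(CO)cc1
Why: Palladium-catalysed alkoxycarbonylation of an enol triflate (oxidative addition to zerovalent palladium formed in situ, CO insertion, alcoholysis of the acyl complex) forms C11–C12. The 4-methoxybenzyl ester is chosen because it later falls to the same acid as the acetal, and the step precedes the side chain so that the allylic acetate never meets zerovalent palladium.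

Step 14
Reactants: 18 4-methoxybenzyl acrylate
Product: 19 C8 alcohol
Conditions: HF·pyridine, pyridine, THF, 0 °C → rt
Reagents that add atoms: none
Why: Fluoride cleavage of the silyl ether under buffered, weakly acidic conditions; a basic fluoride source is avoided so that a C8 alkoxide cannot close onto the C12 ester.

Step 15
Reactants: 20 3-methylfuran-2(5H)-one
Product: 23 4-methoxybenzyl (Z)-4-acetoxy-2-methylbut-2-enoate, via potassium (Z)-4-hydroxy-2-methylbut-2-enoate 21 (not isolated), via 4-methoxybenzyl (Z)-4-hydroxy-2-methylbut-2-enoate 22 (not isolated)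
Conditions: KOH (1 equiv), H2O, 0 °C → rt, then freeze-dry; 4-MeOC6H4CH2Cl, Bu4NI (cat.), DMF, 0 °C → rt; then Ac2O, pyridine, 0 °C
Reagents that add atoms: potassium hydroxide, [K+].[OH-]; 4-methoxybenzyl chloride, COc1ccc(CCl)cc1; acetic anhydride, CC(=O)OC(C)=O
Why: Saponification of the butenolide gives the hydroxy carboxylate with the Z geometry fixed by the former ring; SN2 O-alkylation of the carboxylate and immediate acetylation of the primary alcohol block relactonisation. The double bond is never touched.

Step 16
Reactants: 23 4-methoxybenzyl (Z)-4-acetoxy-2-methylbut-2-enoate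
Product: 24 (Z)-4-acetoxy-2-methylbut-2-enoic acid
Conditions: CF3CO2H, anisole, CH2Cl2, 0 °C
Reagents that add atoms: none
Why: Acidolysis of the 4-methoxybenzyl ester (the benzylic cation is trapped by anisole) frees the acid without base, so the acetate and the Z double bond survive; with its hydroxyl acetylated the acid cannot lactonise.

Step 17
Reactants: 19 C8 alcohol; 24 (Z)-4-acetoxy-2-methylbut-2-enoic acid
Product: 26 C8 (Z)-4-acetoxy-2-methylbut-2-enoate, via mixed 2,4,6-trichlorobenzoic anhydride 25 (not isolated)
Conditions: 24, 2,4,6-Cl3C6H2COCl, Et3N, toluene, rt; then 19, toluene, 70 °C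
Reagents that add atoms: 2,4,6-trichlorobenzoyl chloride, O=C(Cl)c1c(Cl)cc(Cl)cc1Cl (carried only in 25)
Why: Yamaguchi-type esterification through the mixed anhydride, run without a nucleophilic catalyst because such catalysts isomerise Z-2-methylbut-2-enoates to the E isomers by conjugate addition. The equatorial C8 hydroxyl is acylated with retention.

Step 18
Reactants: 26 C8 ester
Product: 27 lactol acid (C15 hemiacetal as both anomers; C12 free acid)
Conditions: CF3CO2H, CH2Cl2, 0 °C; then H2O, rt
Reagents that add atoms: water, O
Why: Acid hydrolyses the mixed acetal to the lactol (oxocarbenium ion, water capture) and cleaves the 4-methoxybenzyl ester by alkyl–oxygen fission in the same operation. O6 stays bound in the five-membered lactol, so the liberated C12 acid has no free hydroxyl to lactonise with.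

Step 19
Reactants: 27 lactol acid
Product: 28 α-methylene lactol acid (C4=C3H2)
Conditions: aq. CH2O (37%), pyrrolidine (20 mol %), EtCO2H (20 mol %), i-PrOH, 45 °C
Reagents that add atoms: formaldehyde, C=O
Why: Amine-catalysed α-methylenation of an aldehyde (enamine from the open hydroxy-aldehyde form of the lactol, Mannich reaction with formaldehyde, β-elimination of the amine) installs C3 on C4, and the product recloses to the lactol. No strong base or hydride is involved, so esters, acetate and acid are untouched.

Step 20
Reactants: 28 α-methylene lactol acid
Product: 29 (5S,6R,7S,8S,10R)-8-[(2Z)-4-acetoxy-2-methylbut-2-enoyloxy]-6,15-dihydroxyelema-1,3,11(13)-trien-12-oic acid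
Conditions: NaBH4, CeCl3·7H2O, THF–EtOH, −20 → 0 °C; pH 5 phosphate buffer work-up
Reagents that add atoms: none
Why: Luche-type 1,2-reduction of the enal in equilibrium with the lactol gives the C15 allylic alcohol and frees the C6 hydroxyl; esters and the carboxylate are inert to NaBH4 at this temperature. The acid is a carboxylate when O6 is released and the work-up stays near pH 5, so closure to the 6,12-lactone should be avoided.

## Compound list

1 | (5R)-5-[(1R,2S,5R)-2-isopropyl-5-methylcyclohexyloxy]furan-2(5H)-one (menthyloxy butenolide) | CC(C)[C@@H]1CC[C@@H](C)C[C@H]1O[C@H]2C=CC(=O)O2 | starting material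
2 | (5R)-5-[(1R,2S,5R)-menthyloxy]dihydrofuran-2(3H)-one | CC(C)[C@@H]1CC[C@@H](C)C[C@H]1O[C@H]2CCC(=O)O2 | intermediate
3 | (5R)-5-[(1R,2S,5R)-menthyloxy]tetrahydrofuran-2-ol, both anomers at C2 | CC(C)[C@@H]1CC[C@@H](C)C[C@H]1O[C@H]2CCC(O)O2 | intermediate
4 | (5R)-5-[(1R,2S,5R)-menthyloxy]tetrahydrofuran-2-yl methanesulfonate | CC(C)[C@@H]1CC[C@@H](C)C[C@H]1O[C@H]2CCC(OS(C)(=O)=O)O2 | intermediate (not isolated)
5 | (2S)-2-[(1R,2S,5R)-menthyloxy]-2,3-dihydrofuran | CC(C)[C@@H]1CC[C@@H](C)C[C@H]1O[C@H]2CC=CO2 | intermediate
6 | 2-methoxy-3-methylphenol | COc1c(C)cccc1O | starting material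
7 | 6,6-dimethoxy-5-methylcyclohexa-2,4-dien-1-one | COC1(OC)C(C)=CC=CC1=O | intermediate (not isolated)
8 | endo cycloadduct, 8,8-dimethoxy-7-methyl-4-[(1R,2S,5R)-menthyloxy]-3-oxatricyclo[5.2.2.0(2,6)]undec-10-en-9-one: bridge C1 (ketal)–C11 (ketone), alkene C8=C9, oxolane (O6, C15, C4) cis-fused at C6/C5 and syn to the alkene, menthyloxy on the convex face | C[C@@]12C=C[C@@H](C(=O)C1(OC)OC)[C@@H]3O[C@@H](O[C@@H]4C[C@H](C)CC[C@H]4C(C)C)C[C@H]23 | intermediate
9 | C11 tertiary alcohol of 8 (C13 methyl syn to C8=C9, hydroxyl towards the oxolane bridge) | C[C@@]12C=C[C@@H]([C@](C)(O)C1(OC)OC)[C@@H]3O[C@@H](O[C@@H]4C[C@H](C)CC[C@H]4C(C)C)C[C@H]23 | intermediate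
10 | C8 alkylborane of 9 (boron syn to the oxolane; drawn in its simplest form as the monoalkylborane) | C[C@@]12C[C@H](B)[C@@H]([C@](C)(O)C1(OC)OC)[C@@H]3O[C@@H](O[C@@H]4C[C@H](C)CC[C@H]4C(C)C)C[C@H]23 | intermediate (not isolated)
11 | C8,C11-diol (C8–C9 saturated; C8 hydroxyl syn to the oxolane, cis to O6, trans to C11) | C[C@@]12C[C@H](O)[C@@H]([C@](C)(O)C1(OC)OC)[C@@H]3O[C@@H](O[C@@H]4C[C@H](C)CC[C@H]4C(C)C)C[C@H]23 | intermediate
12 | C8 tert-butyldimethylsilyl ether of 11 | C[C@@]12C[C@H](O[Si](C)(C)C(C)(C)C)[C@@H]([C@](C)(O)C1(OC)OC)[C@@H]3O[C@@H](O[C@@H]4C[C@H](C)CC[C@H]4C(C)C)C[C@H]23 | intermediate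
13 | keto ester: cyclohexane with C10 (CO2CH3 upper face, CH3 lower face), C7 acetyl (upper face), C8 silyl ether (lower face), 2-menthyloxyoxolane cis-fused at C5/C6 (C4 and O6 lower face) | COC(=O)[C@@]1(C)C[C@H](O[Si](C)(C)C(C)(C)C)[C@@H](C(C)=O)[C@@H]2O[C@@H](O[C@@H]3C[C@H](C)CC[C@H]3C(C)C)C[C@H]12 | intermediate
14 | enol triflate of 13 (C7 bears 1-(trifluoromethanesulfonyloxy)vinyl) | COC(=O)[C@@]1(C)C[C@H](O[Si](C)(C)C(C)(C)C)[C@@H](C(=C)OS(=O)(=O)C(F)(F)F)[C@@H]2O[C@@H](O[C@@H]3C[C@H](C)CC[C@H]3C(C)C)C[C@H]12 | intermediate
15 | primary alcohol (C1 as CH2OH on C10) | OC[C@@]1(C)C[C@H](O[Si](C)(C)C(C)(C)C)[C@@H](C(=C)OS(=O)(=O)C(F)(F)F)[C@@H]2O[C@@H](O[C@@H]3C[C@H](C)CC[C@H]3C(C)C)C[C@H]12 | intermediate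
16 | aldehyde (C1 as CHO on C10) | O=C[C@@]1(C)C[C@H](O[Si](C)(C)C(C)(C)C)[C@@H](C(=C)OS(=O)(=O)C(F)(F)F)[C@@H]2O[C@@H](O[C@@H]3C[C@H](C)CC[C@H]3C(C)C)C[C@H]12 | intermediate
17 | vinyl compound (C10 vinyl, C7 enol triflate) | C=C[C@@]1(C)C[C@H](O[Si](C)(C)C(C)(C)C)[C@@H](C(=C)OS(=O)(=O)C(F)(F)F)[C@@H]2O[C@@H](O[C@@H]3C[C@H](C)CC[C@H]3C(C)C)C[C@H]12 | intermediate
18 | 4-methoxybenzyl acrylate (C7 bears C(=CH2)CO2CH2C6H4OMe; C8 silyl ether) | C=C[C@@]1(C)C[C@H](O[Si](C)(C)C(C)(C)C)[C@@H](C(=C)C(=O)OCc3ccc(OC)cc3)[C@@H]2O[C@@H](O[C@@H]4C[C@H](C)CC[C@H]4C(C)C)C[C@H]12 | intermediate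
19 | C8 alcohol of 18 | C=C[C@@]1(C)C[C@H](O)[C@@H](C(=C)C(=O)OCc3ccc(OC)cc3)[C@@H]2O[C@@H](O[C@@H]4C[C@H](C)CC[C@H]4C(C)C)C[C@H]12 | intermediate
20 | 3-methylfuran-2(5H)-one | CC1=CCOC1=O | starting material
21 | potassium (Z)-4-hydroxy-2-methylbut-2-enoate | [K+].[O-]C(=O)/C(C)=C\CO | intermediate (not isolated)
22 | 4-methoxybenzyl (Z)-4-hydroxy-2-methylbut-2-enoate | COc1ccc(COC(=O)/C(C)=C\CO)cc1 | intermediate (not isolated)
23 | 4-methoxybenzyl (Z)-4-acetoxy-2-methylbut-2-enoate | COc1ccc(COC(=O)/C(C)=C\COC(C)=O)cc1 | intermediate
24 | (Z)-4-acetoxy-2-methylbut-2-enoic acid | OC(=O)/C(C)=C\COC(C)=O | intermediate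
25 | (Z)-4-acetoxy-2-methylbut-2-enoic 2,4,6-trichlorobenzoic anhydride | O=C(OC(=O)/C(C)=C\COC(C)=O)c1c(Cl)cc(Cl)cc1Cl | intermediate (not isolated)
26 | C8 (Z)-4-acetoxy-2-methylbut-2-enoate of 19 | C=C[C@@]1(C)C[C@H](OC(=O)/C(C)=C\COC(C)=O)[C@@H](C(=C)C(=O)OCc3ccc(OC)cc3)[C@@H]2O[C@@H](O[C@@H]4C[C@H](C)CC[C@H]4C(C)C)C[C@H]12 | intermediate
27 | lactol acid (C15 hemiacetal, both anomers; C12 acid) | C=C[C@@]1(C)C[C@H](OC(=O)/C(C)=C\COC(C)=O)[C@@H](C(=C)C(=O)O)[C@@H]2OC(O)C[C@H]12 | intermediate
28 | α-methylene lactol acid (C4=C3H2; both anomers) | C=C[C@@]1(C)C[C@H](OC(=O)/C(C)=C\COC(C)=O)[C@@H](C(=C)C(=O)O)[C@@H]2OC(O)C(=C)[C@H]12 | intermediate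
29 | (5S,6R,7S,8S,10R)-8-[(2Z)-4-acetoxy-2-methylbut-2-enoyloxy]-6,15-dihydroxyelema-1,3,11(13)-trien-12-oic acid | C=C[C@@]1(C)C[C@H](OC(=O)/C(C)=C\COC(C)=O)[C@@H](C(=C)C(=O)O)[C@H](O)[C@@H]1C(=C)CO | target

## Step count and least certain steps

Total: 20 steps. Longest linear sequence: 18 steps (steps 1–14 and 17–20); steps 15–16 make acid 24.

Step 4 (key step). The most likely failure is that self-dimerisation of dienone 7 and slow loss of the acid-sensitive enol ether 5 (methanol addition, elimination of menthol to furan) outrun the cycloaddition, because the dienophile is hindered and is not used in large excess. Incomplete face control by the remote acetal is the second concern; it costs only yield, since the minor adduct is a separable diastereomer. The fallback sets out from 6 and 5 and returns at 8, using a bromine-blocked, isolable dienone. Bromination of 6 para to the hydroxyl with N-bromosuccinimide gives 4-bromo-2-methoxy-3-methylphenol F1. Oxidation with PhI(OAc)2 in methanol gives 4-bromo-6,6-dimethoxy-5-methylcyclohexa-2,4-dien-1-one F2, which does not dimerise readily. F2 and 5 are heated together in toluene without methanol or acid to give the C9-bromo adduct F3. Bu3SnH with a radical initiator then removes the vinylic bromine and gives 8.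

Step 8. The alkoxy radical may abstract hydrogen from a ketal methoxy group (1,5-transfer) instead of fragmenting, or the iodine/acetic acid medium may degrade the acetal. The fallback sets out from 12 and returns at 13, replacing the radical fragmentation by hydrolysis and glycol cleavage. Aqueous trifluoroacetic acid in THF hydrolyses ketal and acetal together to the α-ketol lactol F4. Criegee cleavage with Pb(OAc)4 in methanol gives the keto ester lactol F5. Acetalisation with (1R,2S,5R)-menthol (pyridinium p-toluenesulfonate, molecular sieves) regenerates 13 together with its C15 epimer F6. F6 need not be removed, because both anomers converge on 27 in step 18.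

Step 6. Borane may be delivered to the other alkene face, or partly to C9, because both faces of the bicyclic alkene carry substituents and the preference rests on a steric comparison (methyl against ring oxygen over C8). The fallback sets out from 9 and returns at 11. If the C8-epimeric alcohol F7 is the main product, it is oxidised with Dess–Martin periodinane to the C8 ketone F8 and reduced with NaBH4. Hydride then enters from the same, more accessible face and pushes the hydroxyl to the required side, giving 11.

Step 19. Enamine formation may be slow because the lactol is mostly closed, leaving time for the amine to add to the acrylic acid or for the transient open hydroxy aldehyde to lactonise onto C12. The fallback sets out from 27 and returns at 28 by a stoichiometric, stepwise aminomethylation. Dimethyl(methylidene)ammonium iodide and Et3N in CH2Cl2 give the isolable Mannich base F9, which loses dimethylamine on gentle warming over silica to give 28.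

Step 17. The uncatalysed acylation at 70 °C is slow, and two processes may compete: Z-to-E isomerisation of the activated acyl group, and intramolecular transesterification of the free C8 hydroxyl onto the C12 ester (a trans-fused 8,12-lactone). The fallback sets out from 19 and returns at 26, building the Z alkene after the ester bond. Carbodiimide coupling of 19 with 2-[bis(2,2,2-trifluoroethoxy)phosphoryl]propanoic acid at room temperature gives phosphonate ester F10, where no alkene geometry is at stake. Still–Gennari olefination of F10 with acetoxyacetaldehyde (KN(SiMe3)2, 18-crown-6, THF, −78 °C) then gives 26.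

## Further compounds

F1 | step 4 | 4-bromo-2-methoxy-3-methylphenol | COc1c(C)c(Br)ccc1O
F2 | step 4 | 4-bromo-6,6-dimethoxy-5-methylcyclohexa-2,4-dien-1-one | COC1(OC)C(C)=C(Br)C=CC1=O
F3 | step 4 | C9-bromo analogue of cycloadduct 8 | C[C@@]12C(Br)=C[C@@H](C(=O)C1(OC)OC)[C@@H]3O[C@@H](O[C@@H]4C[C@H](C)CC[C@H]4C(C)C)C[C@H]23
F4 | step 8 | α-ketol lactol (C1 ketone, C11 tertiary alcohol, C15 hemiacetal, C8 silyl ether) | C[C@@]12C[C@H](O[Si](C)(C)C(C)(C)C)[C@@H]([C@](C)(O)C1=O)[C@@H]3OC(O)C[C@H]23
F5 | step 8 | keto ester lactol (13 with C15 hemiacetal in place of the menthyl acetal) | COC(=O)[C@@]1(C)C[C@H](O[Si](C)(C)C(C)(C)C)[C@@H](C(C)=O)[C@@H]2OC(O)C[C@H]12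
F6 | step 8 | C15 epimer of keto ester 13 | COC(=O)[C@@]1(C)C[C@H](O[Si](C)(C)C(C)(C)C)[C@@H](C(C)=O)[C@@H]2O[C@H](O[C@@H]3C[C@H](C)CC[C@H]3C(C)C)C[C@H]12
F7 | step 6 | C8 epimer of diol 11 | C[C@@]12C[C@@H](O)[C@@H]([C@](C)(O)C1(OC)OC)[C@@H]3O[C@@H](O[C@@H]4C[C@H](C)CC[C@H]4C(C)C)C[C@H]23
F8 | step 6 | C8 ketone of the bicyclic C11 carbinol | C[C@@]12CC(=O)[C@@H]([C@](C)(O)C1(OC)OC)[C@@H]3O[C@@H](O[C@@H]4C[C@H](C)CC[C@H]4C(C)C)C[C@H]23
F9 | step 19 | C4 dimethylaminomethyl lactol acid (Mannich base of 27) | C=C[C@@]1(C)C[C@H](OC(=O)/C(C)=C\COC(C)=O)[C@@H](C(=C)C(=O)O)[C@@H]2OC(O)C(CN(C)C)[C@H]12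
F10 | step 17 | C8 2-[bis(2,2,2-trifluoroethoxy)phosphoryl]propanoate of 19 | C=C[C@@]1(C)C[C@H](OC(=O)C(C)P(=O)(OCC(F)(F)F)OCC(F)(F)F)[C@@H](C(=C)C(=O)OCc3ccc(OC)cc3)[C@@H]2O[C@@H](O[C@@H]4C[C@H](C)CC[C@H]4C(C)C)C[C@H]12
A1 | alternative 1 | cyclohexanol from the carbonyl-ene closure (C7 isopropenyl trans to C8 hydroxyl, C4 methyl ester, O6 silyl ether) | C=C[C@@]1(C)C[C@H](O)[C@@H](C(C)=C)[C@H](O[Si](C)(C)C(C)(C)C)[C@@H]1C(=O)OC
A2 | alternative 1 | acyclic aldehyde precursor (C8 aldehyde, C7=C11 trisubstituted alkene) | C=C[C@@](C)(CC=O)[C@@H](C(=O)OC)[C@@H](O[Si](C)(C)C(C)(C)C)C=C(C)C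
A3 | alternative 2 | bridged bromolactone (lactone C1 to C6, bromine on C5, enol ether C8=C9) | O=C1O[C@]2(OC)CC(OC)=C[C@@]1(C)[C@H]2Br
A4 | alternative 2 | 3,5-dimethoxy-1-methylcyclohexa-2,5-diene-1-carboxylic acid | COC1=CC(C)(C(=O)O)C=C(OC)C1
A5 | alternative 3 | bridged lactone aldehyde (formyl on C10, bromide on C7) | O=C[C@@]1(C)C[C@H](O2)C(Br)=C[C@@H]1C2=O
A6 | alternative 3 | 5-bromo-2H-pyran-2-one | O=C1C=CC(Br)=CO1
A7 | alternative 3 | methacrolein | CC(=C)C=O
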